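**Retrosynthetic overview**
- The (E)-β-methoxy enone is made last from the C6 ester (reduction, oxidation, ethynyl addition, oxidation, methanol addition), after the C24 ketal and the C26 silyl ether have been cleaved.
- Ring B is closed by a one-carbon [5+1] step: bis(iodozincio)methane adds to both carbonyls of a ring A 1,5-diketone (C22 ring ketone, C18 methyl ketone) and forms C21–C22 and C18–C21. The feature used is the C21 methylene between the two cis-diaxial tertiary carbinols C18 and C22 of ring B (C14, C15, C17, C18, C21, C22).
- The 1,5-diketone comes from Michael addition of the C14 enolate of a ring A α-keto ketal to (E)-pent-3-en-2-one (C14–C15). The keto ketal comes from a C24 ketone by Rubottom oxidation (oxygen at C26) and hypervalent-iodine α-hydroxylation then oxidation (C22 ketone, C24 ketal).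
- Ring A (C5, C6, C14, C22, C24, C26) is made by an auxiliary-controlled Diels–Alder reaction (C5–C6, C14–C22) of a 2-silyloxy diene from (S)-2-methylbutanal with an N-acryloyl oxazolidinone, followed by C6 methylation.
- Order of ring formation: ring A (step 5), then ring B (step 13).

Key step: step 13

Remark: atom labels C1–C28 are the positions in the target SMILES; on ring A the α face carries the C5 sec-butyl group and the β face the C6 methyl group, O23 and O28; the C26 oxygen carries TBS (delivered from the diene) in place of a triethylsilyl group; diethyl (3-oxobutan-2-yl)phosphonate is taken as a purchasable reagent.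

Step 1
Reactants: 1 (S)-2-methylbutan-1-ol
Product: 2 (S)-2-methylbutanal
Conditions: TEMPO (cat.), KBr (cat.), NaOCl, NaHCO3, CH2Cl2/H2O, 0 °C
Reagents that add atoms: none
Why: TEMPO-catalysed hypochlorite oxidation of a primary alcohol stops at the aldehyde in the buffered two-phase system at 0 °C and is mild enough that the α-stereocentre (C3) should not epimerise.

Step 2
Reactants: 2 (S)-2-methylbutanal; 3 diethyl (3-oxobutan-2-yl)phosphonate
Product: 4 (3E,5S)-3,5-dimethylhept-3-en-2-one
Conditions: Ba(OH)2·8H2O, THF/H2O (40:1), rt
Reagents that add atoms: none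
Why: Horner–Wadsworth–Emmons olefination of the α-branched aldehyde with the β-ketophosphonate under mild Ba(OH)2 conditions should give the E trisubstituted enone (C5=C26) without epimerising C3, the E geometry following from the reversible addition and the more stable elimination pathway of stabilised phosphonates.

Step 3
Reactants: 4 (3E,5S)-3,5-dimethylhept-3-en-2-one
Product: 5 tert-butyl{[(3E,5S)-3,5-dimethylhepta-1,3-dien-2-yl]oxy}dimethylsilane
Conditions: TBSOTf, Et3N, CH2Cl2, 0 °C
Reagents that add atoms: tert-butyldimethylsilyl trifluoromethanesulfonate, CC(C)(C)[Si](C)(C)OS(=O)(=O)C(F)(F)F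
Why: Soft enolisation (silyl triflate and amine) removes a proton from the accessible C22 methyl group and gives the cross-conjugated 2-silyloxy diene (silyl enol ether formation), so that the hindered γ-hydrogen at C3 is not touched and the sec-butyl stereocentre is kept.

Step 4
Reactants: 6 (S)-4-benzyloxazolidin-2-one; 7 acryloyl chloride
Product: 8 (S)-3-acryloyl-4-benzyloxazolidin-2-one
Conditions: MeMgBr, THF, 0 °C; then 7, −78 → 0 °C
Reagents that add atoms: none
Why: N-Acylation of the bromomagnesium salt of the oxazolidinone with the acid chloride at low temperature gives the acryloyl imide without polymerisation and does not involve the auxiliary stereocentre.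

Step 5
Reactants: 5 tert-butyl{[(3E,5S)-3,5-dimethylhepta-1,3-dien-2-yl]oxy}dimethylsilane; 8 (S)-3-acryloyl-4-benzyloxazolidin-2-one
Product: 9 ring A cycloadduct imide (C24=C26 TBS enol ether; C5 sec-butyl and C6 acyl cis on the α face)
Conditions: Et2AlCl (Lewis acid promoter), CH2Cl2, −78 °C
Reagents that add atoms: none
Why: Lewis acid-promoted Diels–Alder reaction of the chelated s-cis acryloyl imide, in which the diene adds endo to the face opposite the benzyl group with its silyloxy-activated C22 terminus on the acrylate β-carbon (C14) and C5 on C6, so that the auxiliary and the endo rule together should fix C5 as in the target and place the C6 acyl group cis to the sec-butyl group.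

Step 6
Reactants: 9 ring A cycloadduct imide
Product: 10 methyl cis-2-[(S)-butan-2-yl]-4-(tert-butyldimethylsilyloxy)-3-methylcyclohex-3-ene-1-carboxylate
Conditions: LiOMe, THF/MeOH, 0 °C; then H2O
Reagents that add atoms: lithium methoxide, [Li+].[O-]C
Why: Acyl transfer by alkoxide attack at the exocyclic imide carbonyl releases the auxiliary and gives the methyl ester, the TBS enol ether being stable to LiOMe at 0 °C and any epimerisation at C6 being irrelevant because that centre is enolised in the next step.

Step 7
Reactants: 10 methyl cis-2-[(S)-butan-2-yl]-4-(tert-butyldimethylsilyloxy)-3-methylcyclohex-3-ene-1-carboxylate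
Product: 11 C6-methylated ester (methyl 2-[(S)-butan-2-yl]-4-(tert-butyldimethylsilyloxy)-1,3-dimethylcyclohex-3-ene-1-carboxylate; 1-CH3 trans to the butan-2-yl group)
Conditions: LiN(iPr)2, THF, −78 °C; MeI, −78 → −30 °C
Reagents that add atoms: iodomethane, CI
Why: Ester enolate alkylation in which the C5 sec-butyl group is held pseudoaxial on the α face by allylic strain with the C26 methyl group and with the exocyclic enolate, so that methyl iodide should enter from the open β face and set the quaternary C6 with CH3 trans and CO2CH3 cis to the sec-butyl group.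

Step 8
Reactants: 11 C6-methylated ester
Product: 13 α-silyloxy ketone (C24 ketone; C26 OTBS on the β face), via silyloxy epoxide 12 (not isolated)
Conditions: mCPBA, CH2Cl2, −20 → 0 °C
Reagents that add atoms: 3-chloroperoxybenzoic acid, OOC(=O)c1cccc(Cl)c1
Why: Rubottom oxidation, in which the peracid is expected to epoxidise the tetrasubstituted silyl enol ether anti to the pseudoaxial sec-butyl group on the neighbouring C5 (the sense known for electrophilic trapping of 3-substituted enolates) and the silyloxy epoxide rearranges with 1,4-silyl migration to the α-silyloxy ketone, which sets C26 with its oxygen on the β face.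

Step 9
Reactants: 13 α-silyloxy ketone
Product: 14 α-hydroxy dimethyl ketal (C22 carbinol as an epimer mixture; C24 dimethyl ketal)
Conditions: PhI(OAc)2, KOH, MeOH, 0 °C → rt
Reagents that add atoms: methanol, CO
Why: Hypervalent-iodine α-hydroxylation of a ketone in methanolic KOH (enolate formation is possible only toward C22, attack on PhI(OAc)2 gives an α-iodanyl ketone, and methoxide addition, epoxide closure and methanolysis follow) should give the C22 carbinol and the C24 dimethyl ketal in one operation, the C22 configuration being of no consequence.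

Step 10
Reactants: 14 α-hydroxy dimethyl ketal
Product: 15 ring A α-keto ketal (C22 ketone; C24 dimethyl ketal; C26 OTBS)
Conditions: Dess–Martin periodinane, CH2Cl2, rt
Reagents that add atoms: none
Why: Dess–Martin oxidation of the only free (secondary) alcohol gives the α-keto ketal under conditions that leave the ketal, the silyl ether and the ester untouched, and it removes the uncontrolled C22 centre.

Step 11
Reactants: 15 ring A α-keto ketal; 16 (E)-pent-3-en-2-one
Product: 17 ring A 1,5-diketone (key-step precursor; C14 side chain on the β face; C15 R)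
Conditions: LiN(iPr)2, THF, −78 °C; 16, −78 °C; AcOH, −78 °C
Reagents that add atoms: none
Why: Michael addition of the lithium enolate, which can form only at C14: the α face of C14 is screened by the axial sec-butyl group on C5 or by the pseudoaxial ester on C6 in the two accessible half-chairs, so the enone should approach from the β face, and the lithium-bridged closed transition state of a ring (E) enolate with an (E) enone should place C6 and the C15 methyl syn, which corresponds to (R) at C15.

Step 12
Reactants: 18 diiodomethane
Product: 19 bis(iodozincio)methane (THF solution)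
Conditions: Zn dust, PbCl2 (cat.), THF, 0 → 25 °C
Reagents that add atoms: zinc, [Zn]
Why: Direct insertion of zinc into both carbon–iodine bonds of diiodomethane, catalysed by a trace of PbCl2, is the standard preparation of the geminal dizinc reagent as a THF solution.

Step 13
Reactants: 17 ring A 1,5-diketone; 19 bis(iodozincio)methane
Product: 21 trans-decalin diol (key-step product; cis-diaxial C18 and C22 hydroxyl groups), via zincio alkoxide 20 (not isolated)
Conditions: 19 (3 equiv), THF, 0 → 25 °C; then H2O
Reagents that add atoms: none
Why: Proposed new method: the first carbon–zinc bond of CH2(ZnI)2 is expected to add to the C22 ketone, which is activated by chelation of divalent zinc between O23 and a methoxy oxygen on C24, and the zinc alkoxide 20 then holds the remaining C21–ZnI bond next to the C18 methyl ketone, which it activates by coordination, so that the second carbonyl addition forms C18–C21 within the same molecule (the reverse order of the two additions would converge on the same ring). The closest known reaction types are the [2+1] addition of this reagent to 1,2-diketones, which gives cis-cyclopropane-1,2-diols by two successive carbonyl additions, and the double nitroaldol reaction of 1,5-dialdehydes with nitromethane. Ring B (C14, C15, C17, C18, C21, C22) closes by 6-exo-trig attack of C21 on the C18 carbonyl through a chair. C22 is controlled by ring A, whose β face at the carbonyl is shielded by the syn-axial C6 methyl and C26 silyloxy groups, so that C21 enters equatorially from the α face, O23 becomes axial and the ring fusion trans. C18 is controlled by the O23–Zn–O20 bridge in the closing chair, which holds O20 axial and cis to O23 while the C15 methyl, the C18 methyl and both ring A bonds stay equatorial. The step needs the two ketones to react in preference to the ester and the ketal, which organozinc reagents do not attack, and ring closure to outrun β-elimination of 20 to the C22 methylene compound, which the pre-organised chelate should favour.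

Step 14
Reactants: 21 trans-decalin diol
Product: 22 decalin triol (C8 primary alcohol)
Conditions: LiAlH4, THF, 0 °C → reflux; then H2O
Reagents that add atoms: none
Why: Hydride reduction of the hindered methyl ester with LiAlH4 gives the primary alcohol at C8, while the ketal, the silyl ether and the two tertiary alkoxides are inert and no stereocentre is affected.

Step 15
Reactants: 22 decalin triol
Product: 23 C8 aldehyde
Conditions: Dess–Martin periodinane, CH2Cl2, 0 °C → rt
Reagents that add atoms: none
Why: Dess–Martin oxidation is selective for the single primary alcohol because the other two hydroxyl groups are tertiary, and the neopentyl aldehyde formed cannot epimerise.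

Step 16
Reactants: 23 C8 aldehyde
Product: 24 C8 propargylic alcohol (mixture of C8 epimers)
Conditions: HC≡CMgBr (excess), THF, 0 °C → rt; then H2O
Reagents that add atoms: ethynylmagnesium bromide, C#C[Mg]Br
Why: Grignard addition of the small ethynyl nucleophile to the hindered aldehyde (the excess reagent first deprotonates the tertiary alcohols) gives the propargylic alcohol as a mixture of C8 epimers, which is of no consequence because C8 is oxidised in step 18.

Step 17
Reactants: 24 C8 propargylic alcohol
Product: 25 C24 ketone with free C26 hydroxyl group (C8 epimers)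
Conditions: 48% aq. HF, MeCN, 0 °C → rt
Reagents that add atoms: water, O
Why: Aqueous HF cleaves the tertiary silyl ether and hydrolyses the dimethyl ketal to the C24 ketone in one acidic operation, placed before the acid-labile methoxy enone is made, and the tertiary and propargylic alcohols should tolerate it.

Step 18
Reactants: 25 C24 ketone with free C26 hydroxyl group
Product: 26 ethynyl ketone
Conditions: Dess–Martin periodinane, CH2Cl2, 0 °C
Reagents that add atoms: none
Why: Dess–Martin oxidation of the only secondary alcohol gives the ethynyl ketone, the three tertiary alcohols and the C24 ketone being inert to the reagent.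

Step 19
Reactants: 26 ethynyl ketone
Product: 27 CNP0304150.3 (target)
Conditions: MeOH, DABCO (cat.), CH2Cl2, 0 °C → rt
Reagents that add atoms: methanol, CO
Why: Amine-catalysed conjugate (oxa-Michael) addition of methanol to the terminal ynone gives the β-methoxy enone, the E isomer being expected because the addition is reversible and E is the more stable geometry, and the hindered tertiary alcohols should not compete with methanol used in excess.

**Compound list**
1 | (S)-2-methylbutan-1-ol | CC[C@H](C)CO | starting material
2 | (S)-2-methylbutanal | CC[C@H](C)C=O | intermediate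
3 | diethyl (3-oxobutan-2-yl)phosphonate | CCOP(=O)(OCC)C(C)C(C)=O | starting material
4 | (3E,5S)-3,5-dimethylhept-3-en-2-one | CC[C@H](C)/C=C(\C)C(C)=O | intermediate
5 | tert-butyl{[(3E,5S)-3,5-dimethylhepta-1,3-dien-2-yl]oxy}dimethylsilane | CC[C@H](C)/C=C(\C)C(=C)O[Si](C)(C)C(C)(C)C | intermediate
6 | (S)-4-benzyloxazolidin-2-one | O=C1N[C@@H](Cc2ccccc2)CO1 | starting material
7 | acryloyl chloride | C=CC(=O)Cl | starting material
8 | (S)-3-acryloyl-4-benzyloxazolidin-2-one | C=CC(=O)N1[C@@H](Cc2ccccc2)COC1=O | intermediate
9 | (S)-4-benzyl-3-{cis-2-[(S)-butan-2-yl]-4-(tert-butyldimethylsilyloxy)-3-methylcyclohex-3-ene-1-carbonyl}oxazolidin-2-one (ring carbons 1 and 2 are C6 and C5; C5 as in the target) | CC[C@H](C)[C@@H]1[C@H](C(=O)N2[C@@H](Cc3ccccc3)COC2=O)CCC(O[Si](C)(C)C(C)(C)C)=C1C | intermediate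
10 | methyl cis-2-[(S)-butan-2-yl]-4-(tert-butyldimethylsilyloxy)-3-methylcyclohex-3-ene-1-carboxylate | CC[C@H](C)[C@@H]1[C@H](C(=O)OC)CCC(O[Si](C)(C)C(C)(C)C)=C1C | intermediate
11 | methyl 2-[(S)-butan-2-yl]-4-(tert-butyldimethylsilyloxy)-1,3-dimethylcyclohex-3-ene-1-carboxylate (1-CH3 trans to the butan-2-yl group; C5 and C6 as in the target) | CC[C@H](C)[C@@H]1[C@](C)(C(=O)OC)CCC(O[Si](C)(C)C(C)(C)C)=C1C | intermediate
12 | silyloxy epoxide of 11 (oxirane oxygen on the β face, trans to the butan-2-yl group) | CC[C@H](C)[C@@H]1[C@](C)(C(=O)OC)CC[C@@]2(O[Si](C)(C)C(C)(C)C)O[C@@]12C | intermediate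
13 | methyl 2-[(S)-butan-2-yl]-3-(tert-butyldimethylsilyloxy)-1,3-dimethyl-4-oxocyclohexane-1-carboxylate (C5, C6 and C26 as in the target) | CC[C@H](C)[C@@H]1[C@](C)(C(=O)OC)CCC(=O)[C@@]1(C)O[Si](C)(C)C(C)(C)C | intermediate
14 | methyl 2-[(S)-butan-2-yl]-3-(tert-butyldimethylsilyloxy)-5-hydroxy-4,4-dimethoxy-1,3-dimethylcyclohexane-1-carboxylate (C22 carbinol epimers; other centres as in 13) | CC[C@H](C)[C@@H]1[C@](C)(C(=O)OC)CC(O)C(OC)(OC)[C@@]1(C)O[Si](C)(C)C(C)(C)C | intermediate
15 | methyl 2-[(S)-butan-2-yl]-3-(tert-butyldimethylsilyloxy)-4,4-dimethoxy-1,3-dimethyl-5-oxocyclohexane-1-carboxylate | CC[C@H](C)[C@@H]1[C@](C)(C(=O)OC)CC(=O)C(OC)(OC)[C@@]1(C)O[Si](C)(C)C(C)(C)C | intermediate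
16 | (E)-pent-3-en-2-one | C/C=C/C(C)=O | starting material
17 | methyl 2-[(S)-butan-2-yl]-3-(tert-butyldimethylsilyloxy)-4,4-dimethoxy-1,3-dimethyl-5-oxo-6-[(R)-4-oxopentan-2-yl]cyclohexane-1-carboxylate (ring A 1,5-diketone; C14 side chain cis to the C6 methyl) | CC[C@H](C)[C@@H]1[C@](C)(C(=O)OC)[C@@H]([C@H](C)CC(C)=O)C(=O)C(OC)(OC)[C@@]1(C)O[Si](C)(C)C(C)(C)C | intermediate
18 | diiodomethane | ICI | starting material
19 | bis(iodozincio)methane | I[Zn]C[Zn]I | intermediate
20 | C22 iodozinc alkoxide of 17 carrying the C21 iodozinciomethyl group on the α face | CC[C@H](C)[C@@H]1[C@](C)(C(=O)OC)[C@@H]([C@H](C)CC(C)=O)[C@](O[Zn]I)(C[Zn]I)C(OC)(OC)[C@@]1(C)O[Si](C)(C)C(C)(C)C | intermediate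
21 | trans-decalin methyl ester with cis-diaxial C18 and C22 hydroxyl groups, C24 dimethyl ketal and C26 OTBS | CC[C@H](C)[C@@H]1[C@](C)(C(=O)OC)[C@H]2[C@H](C)C[C@@](C)(O)C[C@]2(O)C(OC)(OC)[C@@]1(C)O[Si](C)(C)C(C)(C)C | intermediate
22 | decalin triol (C8 hydroxymethyl in place of the ester of 21) | CC[C@H](C)[C@@H]1[C@](C)(CO)[C@H]2[C@H](C)C[C@@](C)(O)C[C@]2(O)C(OC)(OC)[C@@]1(C)O[Si](C)(C)C(C)(C)C | intermediate
23 | C8 aldehyde | CC[C@H](C)[C@@H]1[C@](C)(C=O)[C@H]2[C@H](C)C[C@@](C)(O)C[C@]2(O)C(OC)(OC)[C@@]1(C)O[Si](C)(C)C(C)(C)C | intermediate
24 | C8 propargylic alcohol (C8 epimers) | CC[C@H](C)[C@@H]1[C@](C)(C(O)C#C)[C@H]2[C@H](C)C[C@@](C)(O)C[C@]2(O)C(OC)(OC)[C@@]1(C)O[Si](C)(C)C(C)(C)C | intermediate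
25 | propargylic alcohol with C24 ketone and free C18, C22 and C26 hydroxyl groups (C8 epimers) | CC[C@H](C)[C@@H]1[C@](C)(C(O)C#C)[C@H]2[C@H](C)C[C@@](C)(O)C[C@]2(O)C(=O)[C@@]1(C)O | intermediate
26 | ethynyl ketone | CC[C@H](C)[C@@H]1[C@](C)(C(=O)C#C)[C@H]2[C@H](C)C[C@@](C)(O)C[C@]2(O)C(=O)[C@@]1(C)O | intermediate
27 | CNP0304150.3 | CC[C@H](C)[C@@H]1[C@](C)(C(=O)/C=C/OC)[C@H]2[C@H](C)C[C@@](C)(O)C[C@]2(O)C(=O)[C@@]1(C)O | target

**Step count and risks**

Total step count: 19. Longest linear sequence: 17 steps (steps 1–3, 5–11 and 13–19, from 1).

Steps most likely to fail: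

Step 13 (Proposed new method). The zincio alkoxide may lose zinc oxide by β-elimination and give the C22 methylene compound, the hindered C22 carbonyl may fail to add, or addition at C18 first may leave C18 uncontrolled. The fallback closes ring B with methyl phenyl sulfone as the one-carbon dianion equivalent, in known steps. It sets out from 17: PhSO2CH2Li with CeCl3 (THF, −78 °C) should add to the unhindered C18 ketone and give the β-hydroxy sulfone F1. LiN(iPr)2 (2.2 equiv) should then form the alkoxide and the α-sulfonyl carbanion, which closes onto C22 from the α face and gives the cyclic hydroxy sulfone F2. Reductive desulfonylation (SmI2, HMPA, THF/MeOH) comes back to the route at 21.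

Step 11. The enolate may add 1,2 to the enone or be quenched by proton transfer, the hindered adduct may revert by retro-Michael cleavage, and the facial or syn/anti selectivity may be incomplete. The fallback uses the more electrophilic (E)-1-nitroprop-1-ene, for which ring enolates are known to add 1,4 with a high syn preference. It sets out from 15: the lithium enolate should give the nitro ketone F3. A nitroaldol (Henry) reaction with acetaldehyde then gives the nitro alcohol F4, Dess–Martin oxidation gives the α-nitro ketone F5, and radical denitration (Bu3SnH, AIBN) comes back to the route at 17.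

Step 8. The peracid may approach past the sec-butyl group because the axial C6 methyl group shields the β face, which would give poor facial selectivity at C26. The fallback delivers the oxygen by a directing group. It sets out from 10: the ester enolate is hydroxymethylated with formaldehyde, by the same β-face approach as in step 7, to give the hydroxymethyl ester F6. Hydroxyl-directed epoxidation of the silyl enol ether from the β face (tBuOOH, VO(acac)2) with silyl migration gives the hydroxymethyl silyloxy ketone F7. The primary alcohol is converted into the phenyl thionocarbonate F8 and removed by Barton–McCombie deoxygenation (Bu3SnH, AIBN), which comes back to the route at 13.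

Further compounds
F1 | step 13 | β-hydroxy sulfone from addition of PhSO2CH2Li to the C18 ketone of 17 (C18 epimers) | CC[C@H](C)[C@@H]1[C@](C)(C(=O)OC)[C@@H]([C@H](C)CC(C)(O)CS(=O)(=O)c2ccccc2)C(=O)C(OC)(OC)[C@@]1(C)O[Si](C)(C)C(C)(C)C
F2 | step 13 | cyclic hydroxy sulfone (21 with a phenylsulfonyl group on C21) | CC[C@H](C)[C@@H]1[C@](C)(C(=O)OC)[C@H]2[C@H](C)C[C@@](C)(O)C(S(=O)(=O)c3ccccc3)[C@]2(O)C(OC)(OC)[C@@]1(C)O[Si](C)(C)C(C)(C)C
F3 | step 11 | nitro ketone (17 with CH2NO2 in place of CH2C(=O)CH3) | CC[C@H](C)[C@@H]1[C@](C)(C(=O)OC)[C@@H]([C@H](C)C[N+](=O)[O-])C(=O)C(OC)(OC)[C@@]1(C)O[Si](C)(C)C(C)(C)C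
F4 | step 11 | nitro alcohol from the Henry reaction of F3 with acetaldehyde (C17 and C18 epimers) | CC[C@H](C)[C@@H]1[C@](C)(C(=O)OC)[C@@H]([C@H](C)C(C(C)O)[N+](=O)[O-])C(=O)C(OC)(OC)[C@@]1(C)O[Si](C)(C)C(C)(C)C
F5 | step 11 | α-nitro ketone (17 with a nitro group on C17) | CC[C@H](C)[C@@H]1[C@](C)(C(=O)OC)[C@@H]([C@H](C)C(C(C)=O)[N+](=O)[O-])C(=O)C(OC)(OC)[C@@]1(C)O[Si](C)(C)C(C)(C)C
F6 | step 8 | hydroxymethyl ester (11 with CH2OH in place of the C6 methyl group) | CC[C@H](C)[C@@H]1[C@](CO)(C(=O)OC)CCC(O[Si](C)(C)C(C)(C)C)=C1C
F7 | step 8 | hydroxymethyl silyloxy ketone (13 with CH2OH in place of the C6 methyl group) | CC[C@H](C)[C@@H]1[C@](CO)(C(=O)OC)CCC(=O)[C@@]1(C)O[Si](C)(C)C(C)(C)C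
F8 | step 8 | phenyl thionocarbonate of F7 | CC[C@H](C)[C@@H]1[C@](COC(=S)Oc2ccccc2)(C(=O)OC)CCC(=O)[C@@]1(C)O[Si](C)(C)C(C)(C)C
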